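A leftover is the thing to watch here: 3.00 equiv of reagent on the left-handed substrate leaves 33.3% of the reagent over once both substrates have reacted, so the right-handed substrate can keep reacting after the left-handed one has thinned.

the same everywhere: racemization catalyst 2.5 mol%; added ligand 0.85 mM
- blue: left-handed substrate 0.013 M; right-handed substrate 0.013 M; reagent 3 equiv; the very flask that is asked about, followed so far
- ochre: left-handed substrate 0.019 M; right-handed substrate 0.019 M; reagent 3 equiv; run made earlier
- flask: left-handed substrate 0.013 M; right-handed substrate 0.013 M; reagent 3.00 equiv; time 4.0 min

blue run (percent of the left-handed substrate and right-handed substrate together charged)

| time / s | left-handed product / % | right-handed product / % |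
|---|---|---|
| 10.0 | 19 | 10 |
| 12.0 | 22 | 11 |
| 20.0 | 34 | 13 |
| 30.0 | 32 | 17 |
| 50.0 | 42 | 28 |
| 80.0 | 46 | 27 |

ochre run (percent of the left-handed substrate and right-handed substrate together charged)

| time / min | left-handed product / % | right-handed product / % |
|---|---|---|
| 0.417 | 41 | 18 |
| 0.833 | 43 | 26 |
| 1.33 | 48 | 35 |
| 1.50 | 53 | 35 |
| 2.00 | 50 | 39 |
| 2.50 | 52 | 40 |
| 3.00 | 51 | 43 |

(each reading ± 2 percentage points)

- reagent is single-handed; left-handed substrate and right-handed substrate are mirror images of each other, charged as a racemate, each of them at the stated concentration
- an excess is the difference of the two amounts in percent of their sum
- an excess is below zero if the other one leads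
- the handed part of reagent does not stay in what it makes, so the products of the two hands are mirror images too

* left-handed product and right-handed product together, in percent of the left-handed substrate and right-handed substrate charged together, at 4.0 min
* excess of left-handed product over right-handed product in the product at 4.0 min
* whether the exchange between left-handed substrate and right-handed substrate keeps pace with the reaction: how far the product's excess at 4.0 min gets from its value without exchange to its value with instant exchange (above 80% keeps pace, below 20% hardly takes part, else lags behind)

At any moment both hands meet the same reagent, so their rates stand in the ratio of the selectivity factor s, the ratio of the two rate constants, times the ratio of what is left of each, and this comparison drifts against the left hand as it thins. Without exchange this integrates to a power rule: the left-handed part left equals the right-handed part left raised to s. Pooling the logarithms of the blue readings gives a reading of s of 2.72.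

Reagent appears nowhere in the rule, so without exchange changing its charge moves a flask along this curve, not off it. Changing the concentration at equal equivalents rescales the clock of the two reactions with reagent, if each is first order in substrate and in reagent, so without exchange the flask at 4.0 min matches ochre at 2.74 min. Ochre's readings around that time average 41.5% right-handed product, which leaves 17.0% of the right-handed substrate's charge. The rule then leaves 0.807% of the left-handed charge, so this reckoning gives a yield of 91.1% and an excess of 8.89%.

Catalyst and ligand are expected to act through the exchange, and instant exchange, holding the two substrates equal, gives an excess of 46.2%. The blue readings at 50.0 s leave 16.0% of the left-handed charge against 44.0% of the right-handed, not the equal parts of instant exchange, so this reckoning expects exchange to hardly take part.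

The forecast gives 94%, 6% and "hardly takes part", holding that “exchange should be essentially off”. Its excess is lower than the reckoning's, while on the exchange the two agree.

The flask gives 93.8%, 8.30% and "hardly takes part", the excess getting 4.0% of the way.

    2 racemization catalyst → spent catalyst A (k = 552 M⁻¹ min⁻¹)
    reagent + right-handed substrate → right-handed product (k = 26.8 M⁻¹ min⁻¹)
    racemization catalyst + added ligand ⇌ idle complex, settled at all times (K = 840 M⁻¹)
    left-handed substrate + racemization catalyst ⇌ right-handed substrate + racemization catalyst, rate k4*[racemization catalyst]*[left-handed substrate] forward; the back reaction follows from the equilibrium constant (k = 143 M⁻¹ min⁻¹)
    reagent + left-handed substrate → left-handed product (k = 76.9 M⁻¹ min⁻¹)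
    racemization catalyst → spent catalyst B (k = 0.0987 min⁻¹)

In the flask, the left-handed conversion had half of its turnover up to 4.0 min behind it by 0.274 min, and racemization catalyst stood at 57.2% of its charge at 0.400 min. The right-handed substrate then went on reacting, and the excess went from 26.3% at 1.00 min to 8.30% at 4.0 min, with 37.5% of the reagent still there. Raised to s, the flask's 12% of right-handed charge left gives 0.311% against 0.50% of left-handed charge left. The neighbour with 1.20 equiv of reagent keeps 61% of its right-handed charge, which gives 25.5% against 28% of its left-handed charge.

The readings are simulated with made-up constants; noise was put on by code.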